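## Retrosynthetic overview

1. Target ⇒ enol tosylate **11**: the last C–C bond made is butenolide C4–CH2OH, by a visible-light Ni/Ir decarboxylative hydroxymethylation with glycolic acid.
2. **11** ⇒ tetronic acid **10** ⇒ dioxolanone **9** + ethyl acetate enolate. The butenolide is the only ring built (step 7); the cyclohexene ring is bought in dihydro-β-ionone.
3. **9** ⇒ (Z)-iodo allylic alcohol **6** + malic acetonide acid **8**: the key C(sp3)–C(sp2) bond is made by visible-light Ni/Ir decarboxylative alkenylation. The single stereocentre is bought in D-malic acid.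
4. **6** ⇒ propargyl alcohol + the Grignard of homoallyl bromide **4** (Cu-catalysed carbomagnesiation/I2 sets Z). **4** ⇒ dihydro-β-ionone via a terminal alkyne and Zr-carboalumination/ethylene oxide (sets E).

Assumption: the SMILES is taken as definitive (lactone carbon R; CH2OH of the central alkene cis to the lactone-bearing CH2; distal alkene E). D-(+)-Malic acid is taken as the cheap chiral source; its acetonide **8** is also a catalogue compound, which would remove step 5.

## Route

**Step 1**
Reactants: **1**, dihydro-β-ionone [4-(2,6,6-trimethylcyclohex-1-en-1-yl)butan-2-one]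
Product: **2**, 2-(but-3-yn-1-yl)-1,3,3-trimethylcyclohex-1-ene
Conditions: LDA, THF, −78 °C; ClP(O)(OEt)2, −78 °C → rt; then LDA (2.3 equiv), −78 °C → rt
Reagents that add atoms: none
Why: The kinetic CH3-side enolate is trapped as the enol phosphate and eliminated by excess LDA (Negishi enol-phosphate alkyne synthesis); the tetrasubstituted ring alkene is inert.

**Step 2**
Reactants: **2**
Product: **3**, (3E)-4-methyl-6-(2,6,6-trimethylcyclohex-1-en-1-yl)hex-3-en-1-ol
Conditions: AlMe3, Cp2ZrCl2 (25 mol%), CH2Cl2, 0 °C → rt; evaporate; n-BuLi, hexane/THF, −78 °C; ethylene oxide, −78 → 0 °C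
Reagents that add atoms: trimethylaluminium, C[Al](C)C; ethylene oxide, C1CO1
Why: Negishi Zr-catalysed methylalumination adds Me–Al syn across the terminal alkyne (Me on the internal carbon), and the alkenyl alanate opens ethylene oxide with retention, fixing the E-trisubstituted alkene.

**Step 3**
Reactants: **3**
Product: **4**, 2-[(3E)-6-bromo-3-methylhex-3-en-1-yl]-1,3,3-trimethylcyclohex-1-ene
Conditions: CBr4, PPh3, 2,6-lutidine, CH2Cl2, 0 °C
Reagents that add atoms: carbon tetrabromide, BrC(Br)(Br)Br
Why: Appel bromination of a primary homoallylic alcohol under neutral conditions leaves both alkenes untouched.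

**Step 4**
Reactants: **4**; **5**, propargyl alcohol
Product: **6**, (2Z)-3-iodo-2-[(3E)-4-methyl-6-(2,6,6-trimethylcyclohex-1-en-1-yl)hex-3-en-1-yl]prop-2-en-1-ol
Conditions: **4** (1.5 equiv), Mg, THF; add to ClMgOCH2C≡CH (from **5** + i-PrMgCl, −20 °C), CuI (10 mol%), −10 °C → rt, 16 h; then I2, −30 → 0 °C
Reagents that add atoms: iodine, II
Why: Cu-catalysed anti-carbomagnesiation of the propargylic magnesium alkoxide (Duboudin–Jousseaume) puts the alkyl group on C2 and Mg on C3 in a five-membered chelate cis to CH2O, so iodinolysis with retention gives only the Z-iodide.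

**Step 5**
Reactants: **7**, D-(+)-malic acid [(R)-2-hydroxybutanedioic acid]
Product: **8**, 2-[(4R)-2,2-dimethyl-5-oxo-1,3-dioxolan-4-yl]acetic acid
Conditions: 2,2-dimethoxypropane, p-TsOH·H2O (cat.), rt
Reagents that add atoms: 2,2-dimethoxypropane, COC(C)(C)OC
Why: Acid-catalysed transacetalisation ties up the α-hydroxy acid selectively as the five-membered dioxolanone and leaves the β-carboxyl free, with the R stereocentre untouched.

**Step 6** (key fragment union)
Reactants: **6**; **8** (2 equiv)
Product: **9**, (5R)-5-[(2Z,6E)-3-(hydroxymethyl)-7-methyl-9-(2,6,6-trimethylcyclohex-1-en-1-yl)nona-2,6-dien-1-yl]-2,2-dimethyl-1,3-dioxolan-4-one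
Conditions: Ir[dF(CF3)ppy]2(dtbbpy)PF6 (1 mol%), NiCl2·glyme (10 mol%), dtbbpy (12 mol%), Cs2CO3 (1 equiv, gives the Cs carboxylate only), DMSO, 450 nm LEDs, 25 °C
Reagents that add atoms: none
Why: Ni/photoredox decarboxylative C(sp3)–C(sp2) cross-coupling: excited Ir(III) oxidises the primary carboxylate, CO2 loss gives a CH2 radical one carbon away from the stereocentre (so R is kept), and the alkenyl–Ni from oxidative addition into C–I couples with retention of the Z geometry; the ester-level carbonyl next to the radical rules out 1,2-shift pathways.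

**Step 7** (butenolide ring)
Reactants: **9**
Product: **10**, (5R)-4-hydroxy-5-[(2Z,6E)-3-(hydroxymethyl)-7-methyl-9-(2,6,6-trimethylcyclohex-1-en-1-yl)nona-2,6-dien-1-yl]furan-2(5H)-one
Conditions: LiCH2CO2Et (LDA/EtOAc, 4 equiv), THF, −78 → −20 °C; then 1 M HCl, THF, rt
Reagents that add atoms: ethyl acetate, CCOC(C)=O
Why: Claisen-type acylation of the ester enolate by the activated dioxolanone carbonyl releases acetone and the C–O alkoxide, which lactonises onto the new β-keto ester to give the tetronic acid without breaking the stereocentre's C–O bond (any **9** that has trans-lactonised onto the allylic OH converges to the same product).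

**Step 8**
Reactants: **10**
Product: **11**, (2R)-2-[(2Z,6E)-3-(hydroxymethyl)-7-methyl-9-(2,6,6-trimethylcyclohex-1-en-1-yl)nona-2,6-dien-1-yl]-5-oxo-2,5-dihydrofuran-3-yl 4-methylbenzenesulfonate
Conditions: TsCl (1.05 equiv), i-Pr2NEt (1.1 equiv), CH2Cl2, −10 → 0 °C
Reagents that add atoms: p-toluenesulfonyl chloride, Cc1ccc(cc1)S(Cl)(=O)=O
Why: The tetronic acid (pKa about 4) is fully ionised by the amine, and O-sulfonylation of the tetronate should be much faster than tosylation of the neutral primary allylic alcohol without DMAP (chemoselective enol sulfonate formation).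

**Step 9**
Reactants: **11**
Product: **12**, (6Z)-neomanoalide [(5R)-4-(hydroxymethyl)-5-[(2Z,6E)-3-(hydroxymethyl)-7-methyl-9-(2,6,6-trimethylcyclohex-1-en-1-yl)nona-2,6-dien-1-yl]furan-2(5H)-one]
Conditions: HOCH2CO2H (3 equiv), Cs2CO3 (1.5 equiv), Ir[dF(CF3)ppy]2(dtbbpy)PF6 (2 mol%), NiCl2·glyme (10 mol%), dtbbpy (12 mol%), DMSO, 450 nm LEDs, 25 °C
Reagents that add atoms: glycolic acid, OCC(O)=O
Why: Proposed new method: decarboxylative hydroxymethylation of a tetronate enol tosylate — excited Ir(III) oxidises cesium glycolate, CO2 loss gives •CH2OH site-specifically (no HAT reagent that could attack the allylic C–H bonds), and this radical is captured by the alkenyl–Ni(II) formed by Ni(0) insertion into the vinylogous C–OTs bond, with C–C reductive elimination from Ni(III); a background Giese addition at C4, reduction and E1cB loss of TsO⁻ leads to the same product, the only base is the carboxylate so the γ-stereocentre is not epimerised, and the closest known reactions are Ni/photoredox decarboxylative alkenylation of α-oxy acids with vinyl halides and Pd couplings of 4-tosyloxyfuranones.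

## Compound list

1 | dihydro-β-ionone | CC1=C(CCC(C)=O)C(C)(C)CCC1 | starting material
2 | 2-(but-3-yn-1-yl)-1,3,3-trimethylcyclohex-1-ene | CC1=C(CCC#C)C(C)(C)CCC1 | intermediate
3 | (3E)-4-methyl-6-(2,6,6-trimethylcyclohex-1-en-1-yl)hex-3-en-1-ol | CC1=C(CC/C(C)=C/CCO)C(C)(C)CCC1 | intermediate
4 | 2-[(3E)-6-bromo-3-methylhex-3-en-1-yl]-1,3,3-trimethylcyclohex-1-ene | CC1=C(CC/C(C)=C/CCBr)C(C)(C)CCC1 | intermediate
5 | propargyl alcohol | C#CCO | starting material
6 | (2Z)-3-iodo-2-[(3E)-4-methyl-6-(2,6,6-trimethylcyclohex-1-en-1-yl)hex-3-en-1-yl]prop-2-en-1-ol | CC1=C(CC/C(C)=C/CC/C(=C/I)CO)C(C)(C)CCC1 | intermediate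
7 | D-(+)-malic acid, (R) | OC(=O)C[C@@H](O)C(=O)O | starting material
8 | 2-[(4R)-2,2-dimethyl-5-oxo-1,3-dioxolan-4-yl]acetic acid | OC(=O)C[C@H]1OC(C)(C)OC1=O | intermediate
9 | (5R)-5-[(2Z,6E)-3-(hydroxymethyl)-7-methyl-9-(2,6,6-trimethylcyclohex-1-en-1-yl)nona-2,6-dien-1-yl]-2,2-dimethyl-1,3-dioxolan-4-one | CC1=C(CC/C(C)=C/CC/C(=C/C[C@H]2OC(C)(C)OC2=O)CO)C(C)(C)CCC1 | intermediate
10 | (5R)-4-hydroxy-5-[same (2Z,6E) side chain]furan-2(5H)-one | CC1=C(CC/C(C)=C/CC/C(=C/C[C@H]2OC(=O)C=C2O)CO)C(C)(C)CCC1 | intermediate
11 | (2R)-2-[same side chain]-5-oxo-2,5-dihydrofuran-3-yl 4-methylbenzenesulfonate | CC1=C(CC/C(C)=C/CC/C(=C/C[C@H]2OC(=O)C=C2OS(=O)(=O)c3ccc(C)cc3)CO)C(C)(C)CCC1 | intermediate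
12 | (6Z)-neomanoalide | CC1=C(CC/C(C)=C/CC/C(=C/C[C@H]2OC(=O)C=C2CO)CO)C(C)(C)CCC1 | target

## Step count and risks

Total steps: 9. Longest linear sequence: 8 (steps 1–4, 6–9). No protecting-group steps.

Steps most likely to fail:

- **Step 9 (proposed new step).** Risks are slow Ni insertion into C–OTs, over-oxidation of •CH2OH to formaldehyde, carboxylate attack at C4, and a second radical addition to the product. Fallback (known chemistry): make the enol triflate of **10** and install CH2OH by Pd(0)/LiCl Stille coupling with Bu3SnCH2OH, a neutral two-electron cross-coupling instead of radical chemistry.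
- **Step 6.** Risks are low efficiency for a primary carboxylic acid and Ni-mediated C–O coupling with the carboxylate or free OH. Fallback: a polar union from the L-serine chiral pool — CuI-catalysed C3-opening of methyl (R)-glycidate by the alkenylmagnesium of step 4 (before the iodine quench), then O-acetylation and LiHMDS Dieckmann cyclisation of the α-hydroxy ester to the same tetronic acid **10**.
- **Step 8.** The risk is competing tosylation or chlorination of the primary allylic alcohol. Fallback: change the protecting-group strategy — silylate **6** (TBSCl, imidazole), carry the TBS ether through steps 6–9 (Tf2O can then be used for enol activation) and desilylate last with HF·pyridine (two extra steps).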